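**Retrosynthetic overview**
1. Feature: the core is a trans-(2R,3R)-2-aryl-1,4-benzodioxane. The chain O1–C2(aryl)–C3–O4 is fused to a benzo ring with three neighbouring oxygens (O1 on C8a, O4 on C4a, OAr on C5) and a carbon substituent at C7, and C2 bears a 3,4,5-trioxygenated phenyl ring. This is the skeleton of (2R,3R)-dihydromyricetin with one oxygen placed between C4 and C4a, so that C4 becomes the exocyclic CH2O carbon.
2. Late disconnections: the catechol acetonide, the CH2–O bond to magnolol (Mitsunobu), CH2OH back to the ester, the C7–allyl bond (Stille on the 7-triflate), and both 4-allylphenyl ether bonds (one double Chan–Lam coupling).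
3. Core disconnections: the O4–C3 bond (phenoxide SN2 on the C3 mesylate with inversion, after methanolysis of a seven-membered aryl lactone), then the C4a–O4 bond (Baeyer–Villiger oxygen insertion into the flavanonol ketone).
4. Ring order: rings A, B and the pyranone come with the chiral pool. The dioxole protecting ring is made first, the pyranone is then expanded to a 1,5-benzodioxepin-2-one, and this is contracted to the 1,4-dioxane ring.
5. Every alkene and every copper-mediated step comes after the peracid step and after the α-hydroxy ketone has gone.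

Key step: step 5

Remark: commercial dihydromyricetin is taken to be the natural (2R,3R)-(+) enantiomer. The flavonoid atom labels (O1, C2, C3, C4, C4a, C5–C8, C8a) are kept throughout, the inserted oxygen is called O4, and the benzodioxanes are numbered as in the target (aryl on C2, former C4 on C3).

**Step 1**
Reactants: 1 (2R,3R)-dihydromyricetin
Product: 2 (2R,3R)-3,5,7-trihydroxy-2-(7-hydroxy-2,2-dimethyl-1,3-benzodioxol-5-yl)chroman-4-one (ring B acetonide)
Conditions: Me2C(OMe)2 (5 equiv), p-TsOH·H2O (5 mol %), THF–toluene, reflux through 4 Å MS, Ar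
Reagents that add atoms: 2,2-dimethoxypropane, COC(C)(C)OC
Why: Acid-catalysed transketalisation (catechol acetonide formation) should give one product without touching C2 or C3, because only two vicinal phenols can close the five-membered dioxole, the two vicinal pairs of the pyrogallol ring B are equivalent by rotation, and neither the meta-related ring A phenols nor the lone 3-OH can form a cyclic ketal.

**Step 2**
Reactants: 2 ring B acetonide
Product: 3 (2R,3R)-3,5-dihydroxy-2-(7-hydroxy-2,2-dimethyl-1,3-benzodioxol-5-yl)-4-oxochroman-7-yl triflate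
Conditions: PhNTf2 (1.0 equiv), i-Pr2NEt (1.1 equiv), CH2Cl2–DMF, 0 °C to rt, Ar
Reagents that add atoms: N-phenylbis(trifluoromethanesulfonimide), FC(F)(F)S(=O)(=O)N(c1ccccc1)S(=O)(=O)C(F)(F)F
Why: Chemoselective O-triflation with a mild triflyl donor should hit only the 7-OH, which is para to the carbonyl (a vinylogous acid) and is the one hydroxyl ionised by one equivalent of amine, whereas the 5-OH is held in the hydrogen bond to C4=O and the ring B phenol and 3-OH are much less acidic.

**Step 3**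
Reactants: 3 7-triflate
Product: 4 (2R,3R)-2-(7-acetoxy-2,2-dimethyl-1,3-benzodioxol-5-yl)-3,5-dihydroxy-4-oxochroman-7-yl triflate
Conditions: Ac2O (1.05 equiv), Et3N (1.2 equiv), CH2Cl2, −10 °C
Reagents that add atoms: acetic anhydride, CC(=O)OC(C)=O
Why: Selective phenol acetylation should work because the unchelated ring B phenoxide is acylated before the hindered hydrogen-bonded 3-OH and the chelated 5-OH; an acetate is used here instead of an early aryl ether because a Cu(OAc)2/air arylation at this stage would meet an α-hydroxy ketone that divalent copper can dehydrogenate to the flavonol, and because the acetate leaves without an extra step in step 6.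

**Step 4**
Reactants: 4 ring B acetate
Product: 5 (2R,3R)-2-(7-acetoxy-2,2-dimethyl-1,3-benzodioxol-5-yl)-5-hydroxy-3-(mesyloxy)-4-oxochroman-7-yl triflate (key-step precursor)
Conditions: MsCl (1.3 equiv), Et3N (1.6 equiv), CH2Cl2, −30 to 0 °C
Reagents that add atoms: methanesulfonyl chloride, CS(=O)(=O)Cl
Why: Mesylation of the secondary alcohol follows the usual flavanonol reactivity order (3-OH before the chelated 5-OH) and keeps the C3–O bond and so the configuration, while the low temperature and the equatorial mesylate, which has no anti-periplanar H on C2, should hold back elimination to the flavone.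

**Step 5**
Reactants: 5 3-O-mesyl-7-O-triflyl flavanonol
Product: 7 (3R,4R)-4-(7-acetoxy-2,2-dimethyl-1,3-benzodioxol-5-yl)-9-hydroxy-3-(mesyloxy)-2-oxo-3,4-dihydro-2H-1,5-benzodioxepin-7-yl triflate (C2 R and C3 R in flavonoid labels), via Criegee adduct 6 (not isolated)
Conditions: mCPBA (3 equiv), CH2Cl2, 0 to 40 °C, dark; aq. Na2S2O3, then cold aq. NaHCO3 wash
Reagents that add atoms: mCPBA (3-chloroperbenzoic acid), O=C(OO)c1cccc(Cl)c1
Why: The peracid adds to the C4 carbonyl, which the 5-OH hydrogen bond and the 7-triflate make more electrophilic, to give Criegee adduct 6, and loss of 3-chlorobenzoate is coupled to a 1,2-shift of C4a from C4 to the peroxide oxygen, which forms the C4a–O4 bond. This is the Baeyer–Villiger oxidation of a chroman-4-one or flavanone (Dakin-type aryl migration of an ortho-oxygenated aryl ketone), a known entry to 3,4-dihydro-1,5-benzodioxepin-2-ones. The seven-membered ring arises by one-atom expansion of the pyranone and not by a cyclisation, so no new ring-closing event is needed. No stereocentre is created: C2 is remote, C3 is the carbon that does not migrate, and the neutral to weakly acidic medium should not enolise C3, so both keep the configuration of the chiral pool. The selectivity required is migration of aryl C4a over alkyl C3, and it is secured because C4a is flanked by two oxygen donors (O1 on C8a and OH on C5) that carry the developing positive charge, whereas C3 bears the strongly electron-withdrawing mesylate. Chemoselectivity is secured because no alkene is present yet and ring B is tempered by its acetate.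

**Step 6**
Reactants: 7 seven-membered aryl lactone
Product: 10 methyl (2R,3S)-5-hydroxy-2-(7-hydroxy-2,2-dimethyl-1,3-benzodioxol-5-yl)-7-(triflyloxy)-2,3-dihydro-1,4-benzodioxine-3-carboxylate (trans), via seco mesylate ester 8 (not isolated), via benzodioxane acetate 9 (not isolated)
Conditions: K2CO3 (2.5 equiv), degassed MeOH–THF, 0 °C to rt, Ar; pH 5 buffer
Reagents that add atoms: methanol, CO
Why: Transesterification of the activated aryl lactone frees the C4a phenoxide, which displaces the α-mesyloxy ester in a 6-exo-tet SN2 reaction (intramolecular Williamson etherification) with inversion at C3; because C4 leaves the ring in the same event this should give the trans ester with the spatial arrangement of the target (the descriptor S at C3 reflects only the high rank of CO2Me), the C5 phenoxide would have to close a seven-membered ring and should lose, and the ring B acetate is methanolysed in the same pot.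

**Step 7**
Reactants: 11 1-allyl-4-bromobenzene
Product: 14 4-allylphenylboronic acid, via 4-allylphenyllithium 12 (not isolated), via lithium triisopropyl borate complex 13 (not isolated)
Conditions: n-BuLi (1.05 equiv), THF, −78 °C; B(Oi-Pr)3, −78 °C to rt; 1 M HCl
Reagents that add atoms: triisopropyl borate, CC(C)OB(OC(C)C)OC(C)C; water, O
Why: Bromine–lithium exchange, electrophilic borylation and hydrolysis form a standard boronic acid synthesis, and at −78 °C the exchange should outrun deprotonation of the benzylic-allylic CH2.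

**Step 8**
Reactants: 10 diphenol ester; 14 4-allylphenylboronic acid
Product: 17 methyl (2R,3S)-5-(4-allylphenoxy)-2-[7-(4-allylphenoxy)-2,2-dimethyl-1,3-benzodioxol-5-yl]-7-(triflyloxy)-2,3-dihydro-1,4-benzodioxine-3-carboxylate, via C5 monoaryl ether 15 (not isolated), via ring B monoaryl ether 16 (not isolated)
Conditions: 14 (5 equiv), Cu(OAc)2 (3 equiv), pyridine (10 equiv), 4 Å MS, CH2Cl2, dry air, rt
Reagents that add atoms: none
Why: Chan–Lam O-arylation should take place at both hydroxyls because, with C4 out of the ring, each is an ordinary unchelated phenol, and the room-temperature, weakly basic conditions leave the aryl triflate, the ester-bearing stereocentre and the allyl groups alone.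

**Step 9**
Reactants: 17 bis(aryl ether) triflate
Product: 18 methyl (2R,3S)-7-allyl-5-(4-allylphenoxy)-2-[7-(4-allylphenoxy)-2,2-dimethyl-1,3-benzodioxol-5-yl]-2,3-dihydro-1,4-benzodioxine-3-carboxylate
Conditions: allylSnBu3 (1.5 equiv), Pd(PPh3)4 (5 mol %), LiCl (3 equiv), dioxane, 95 °C, Ar
Reagents that add atoms: allyltributylstannane, C=CC[Sn](CCCC)(CCCC)CCCC
Why: Stille coupling of an aryl triflate with an allylstannane in the presence of LiCl is well established, the C7–OTf bond is the only site open to oxidative addition of zerovalent palladium, and the neutral medium does not threaten C3.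

**Step 10**
Reactants: 18 triallyl ester
Product: 19 [(2R,3R)-7-allyl-5-(4-allylphenoxy)-2-[7-(4-allylphenoxy)-2,2-dimethyl-1,3-benzodioxol-5-yl]-2,3-dihydro-1,4-benzodioxin-3-yl]methanol
Conditions: LiAlH4 (1.5 equiv), THF, 0 °C; H2O, aq. NaOH
Reagents that add atoms: none
Why: Hydride reduction of the ester to the primary alcohol is faster than any enolisation and spares aryl ethers, the ketal and isolated alkenes; the descriptor at C3 returns to R only because CH2OH ranks below C2.

**Step 11**
Reactants: 19 primary alcohol; 20 magnolol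
Product: 21 5,5'-diallyl-2'-{[(2R,3R)-7-allyl-5-(4-allylphenoxy)-2-[7-(4-allylphenoxy)-2,2-dimethyl-1,3-benzodioxol-5-yl]-2,3-dihydro-1,4-benzodioxin-3-yl]methoxy}biphenyl-2-ol
Conditions: 20 (3 equiv), PPh3 (1.5 equiv), DIAD (1.5 equiv), THF, 0 °C to rt
Reagents that add atoms: none
Why: Mitsunobu etherification takes place at the primary CH2, so no stereocentre is involved, and an excess of the C2-symmetric bisphenol should ensure mono-alkylation because the remaining hydroxyl of the product is more hindered.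

**Step 12**
Reactants: 21 magnolol ether acetonide
Product: 22 target CNP0231734.1
Conditions: TFA–H2O (9:1, 20 vol % in CH2Cl2), 0 °C to rt, short contact time
Reagents that add atoms: none
Why: Acid hydrolysis of the catechol acetonide frees the two ring B hydroxyls under conditions too mild to add acid across the terminal alkenes, and any reversible ionisation of the benzylic C2–O1 bond would re-close to the more stable trans ring while C3 holds the absolute configuration.

**Compound list**
1 | (2R,3R)-dihydromyricetin | O=C1c2c(O)cc(O)cc2O[C@H](c2cc(O)c(O)c(O)c2)[C@H]1O | starting material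
2 | (2R,3R)-3,5,7-trihydroxy-2-(7-hydroxy-2,2-dimethyl-1,3-benzodioxol-5-yl)chroman-4-one | Oc1cc([C@H]2Oc3cc(O)cc(O)c3C(=O)[C@@H]2O)cc4OC(C)(C)Oc14 | intermediate
3 | (2R,3R)-3,5-dihydroxy-2-(7-hydroxy-2,2-dimethyl-1,3-benzodioxol-5-yl)-4-oxochroman-7-yl triflate | Oc1cc([C@H]2Oc3cc(OS(=O)(=O)C(F)(F)F)cc(O)c3C(=O)[C@@H]2O)cc4OC(C)(C)Oc14 | intermediate
4 | (2R,3R)-2-(7-acetoxy-2,2-dimethyl-1,3-benzodioxol-5-yl)-3,5-dihydroxy-4-oxochroman-7-yl triflate | CC(=O)Oc1cc([C@H]2Oc3cc(OS(=O)(=O)C(F)(F)F)cc(O)c3C(=O)[C@@H]2O)cc4OC(C)(C)Oc14 | intermediate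
5 | (2R,3R)-2-(7-acetoxy-2,2-dimethyl-1,3-benzodioxol-5-yl)-5-hydroxy-3-(mesyloxy)-4-oxochroman-7-yl triflate | CC(=O)Oc1cc([C@H]2Oc3cc(OS(=O)(=O)C(F)(F)F)cc(O)c3C(=O)[C@@H]2OS(C)(=O)=O)cc4OC(C)(C)Oc14 | intermediate (key-step precursor)
6 | Criegee adduct of 5: C4 carries OH and the 3-chloroperbenzoate group, C4 configuration undefined | CC(=O)Oc1cc([C@H]2Oc3cc(OS(=O)(=O)C(F)(F)F)cc(O)c3C(O)(OOC(=O)c5cccc(Cl)c5)[C@@H]2OS(C)(=O)=O)cc4OC(C)(C)Oc14 | intermediate (not isolated)
7 | (3R,4R)-4-(7-acetoxy-2,2-dimethyl-1,3-benzodioxol-5-yl)-9-hydroxy-3-(mesyloxy)-2-oxo-3,4-dihydro-2H-1,5-benzodioxepin-7-yl triflate | CC(=O)Oc1cc([C@H]2Oc3cc(OS(=O)(=O)C(F)(F)F)cc(O)c3OC(=O)[C@@H]2OS(C)(=O)=O)cc4OC(C)(C)Oc14 | intermediate (key-step product)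
8 | methyl (2R,3R)-3-(7-acetoxy-2,2-dimethyl-1,3-benzodioxol-5-yl)-3-[2,3-dihydroxy-5-(triflyloxy)phenoxy]-2-(mesyloxy)propanoate | CC(=O)Oc1cc([C@@H](Oc2cc(OS(=O)(=O)C(F)(F)F)cc(O)c2O)[C@@H](OS(C)(=O)=O)C(=O)OC)cc3OC(C)(C)Oc13 | intermediate (not isolated)
9 | methyl (2R,3S)-2-(7-acetoxy-2,2-dimethyl-1,3-benzodioxol-5-yl)-5-hydroxy-7-(triflyloxy)-2,3-dihydro-1,4-benzodioxine-3-carboxylate | CC(=O)Oc1cc([C@H]2Oc3cc(OS(=O)(=O)C(F)(F)F)cc(O)c3O[C@@H]2C(=O)OC)cc4OC(C)(C)Oc14 | intermediate (not isolated)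
10 | methyl (2R,3S)-5-hydroxy-2-(7-hydroxy-2,2-dimethyl-1,3-benzodioxol-5-yl)-7-(triflyloxy)-2,3-dihydro-1,4-benzodioxine-3-carboxylate | Oc1cc([C@H]2Oc3cc(OS(=O)(=O)C(F)(F)F)cc(O)c3O[C@@H]2C(=O)OC)cc4OC(C)(C)Oc14 | intermediate
11 | 1-allyl-4-bromobenzene | C=CCc1ccc(Br)cc1 | starting material
12 | 4-allylphenyllithium | [Li]c1ccc(CC=C)cc1 | intermediate (not isolated)
13 | lithium (4-allylphenyl)triisopropoxyborate | [Li+].C=CCc1ccc(cc1)[B-](OC(C)C)(OC(C)C)OC(C)C | intermediate (not isolated)
14 | 4-allylphenylboronic acid | OB(O)c1ccc(CC=C)cc1 | intermediate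
15 | methyl (2R,3S)-5-(4-allylphenoxy)-2-(7-hydroxy-2,2-dimethyl-1,3-benzodioxol-5-yl)-7-(triflyloxy)-2,3-dihydro-1,4-benzodioxine-3-carboxylate | Oc1cc([C@H]2Oc3cc(OS(=O)(=O)C(F)(F)F)cc(Oc5ccc(CC=C)cc5)c3O[C@@H]2C(=O)OC)cc4OC(C)(C)Oc14 | intermediate (not isolated)
16 | methyl (2R,3S)-2-[7-(4-allylphenoxy)-2,2-dimethyl-1,3-benzodioxol-5-yl]-5-hydroxy-7-(triflyloxy)-2,3-dihydro-1,4-benzodioxine-3-carboxylate | C=CCc1ccc(Oc2cc([C@H]3Oc4cc(OS(=O)(=O)C(F)(F)F)cc(O)c4O[C@@H]3C(=O)OC)cc6OC(C)(C)Oc26)cc1 | intermediate (not isolated)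
17 | methyl (2R,3S)-5-(4-allylphenoxy)-2-[7-(4-allylphenoxy)-2,2-dimethyl-1,3-benzodioxol-5-yl]-7-(triflyloxy)-2,3-dihydro-1,4-benzodioxine-3-carboxylate | C=CCc1ccc(Oc2cc([C@H]3Oc4cc(OS(=O)(=O)C(F)(F)F)cc(Oc5ccc(CC=C)cc5)c4O[C@@H]3C(=O)OC)cc6OC(C)(C)Oc26)cc1 | intermediate
18 | methyl (2R,3S)-7-allyl-5-(4-allylphenoxy)-2-[7-(4-allylphenoxy)-2,2-dimethyl-1,3-benzodioxol-5-yl]-2,3-dihydro-1,4-benzodioxine-3-carboxylate | C=CCc1ccc(Oc2cc([C@H]3Oc4cc(CC=C)cc(Oc5ccc(CC=C)cc5)c4O[C@@H]3C(=O)OC)cc6OC(C)(C)Oc26)cc1 | intermediate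
19 | [(2R,3R)-7-allyl-5-(4-allylphenoxy)-2-[7-(4-allylphenoxy)-2,2-dimethyl-1,3-benzodioxol-5-yl]-2,3-dihydro-1,4-benzodioxin-3-yl]methanol | C=CCc1ccc(Oc2cc([C@H]3Oc4cc(CC=C)cc(Oc5ccc(CC=C)cc5)c4O[C@@H]3CO)cc6OC(C)(C)Oc26)cc1 | intermediate
20 | magnolol (5,5'-diallylbiphenyl-2,2'-diol) | C=CCc1ccc(O)c(-c2cc(CC=C)ccc2O)c1 | starting material
21 | magnolol mono-ether of 19 (ring B acetonide still in place) | C=CCc1ccc(Oc2cc([C@H]3Oc4cc(CC=C)cc(Oc5ccc(CC=C)cc5)c4O[C@@H]3COc7ccc(CC=C)cc7-c8cc(CC=C)ccc8O)cc6OC(C)(C)Oc26)cc1 | intermediate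
22 | CNP0231734.1, (2R,3R)-benzodioxane | C=CCc1ccc(Oc2cc([C@H]3Oc4cc(CC=C)cc(Oc5ccc(CC=C)cc5)c4O[C@@H]3COc3ccc(CC=C)cc3-c3cc(CC=C)ccc3O)cc(O)c2O)cc1 | target

**Step count**
Total steps: 12. Longest linear sequence: 11 (steps 1–6 and 8–12).

**Steps most likely to fail**

Step 5. Peracid addition and the aryl shift may be slow, because the triflate para to C4a withdraws electron density from the migrating carbon. Oxidation of the free phenol by excess peracid could then compete.
- The fallback changes the point at which the C7 handle is made, so that the insertion runs on a donor-substituted, phloroglucinol-type ring A. This is the flavanone class on which the Baeyer–Villiger reaction is best established.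
- It sets out from 2. TIPSCl and imidazole in DMF at 0 °C should silylate the acidic 7-OH to give the 7-O-triisopropylsilyl ether F1.
- Acetylation as in step 3 gives the ring B acetate F2, and mesylation as in step 4 gives the 3-O-mesylate F3.
- mCPBA (1.5 equiv) in CH2Cl2 gives the silyloxy lactone F4, and K2CO3 in MeOH at 0 °C gives the silyloxy diphenol ester F5.
- Double Chan–Lam coupling with 14 gives the bis(aryl ether) F6, and TBAF buffered with AcOH frees the C7 phenol F7.
- PhNTf2 with Et3N converts F7 into 17, where the route is rejoined.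

Step 6. Base may remove the acidic proton at C3 of the opened α-mesyloxy ester. This could lead to β-elimination of the O1 phenoxide or to scrambling at C3 before ring closure, and methoxide may also attack the triflate at sulfur.
- The fallback forms the O4–C3 bond under neutral conditions from an alcohol instead of a sulfonate.
- It sets out from 4. Ac2O (1.1 equiv) with pyridine and catalytic DMAP gives the 3-O-acetate F8.
- mCPBA as in step 5 gives the acetoxy lactone F9, in which the acyloxy group again disfavours C3 migration.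
- Brief K2CO3/MeOH treatment removes both acetates and opens the lactone to the α-hydroxy ester triphenol F10.
- An intramolecular Mitsunobu reaction (PPh3, DIAD, dilute THF, 0 °C) closes the six-membered ring with inversion at C3 and gives 10, where the route is rejoined.

Step 8. The second arylation may stall, while protodeboronation and homocoupling use up the boronic acid and leave mixtures of the two monoaryl ethers.
- The fallback is a copper-free O-arylation followed by one extra pair of cross-couplings.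
- It sets out from 10. Commercial bis(4-bromophenyl)iodonium triflate (2.5 equiv) with K2CO3 in MeCN at 40 °C should give the bis(4-bromophenyl) ether F11.
- A threefold Stille allylation (allylSnBu3, Pd(PPh3)4, LiCl, dioxane, 95 °C) at the two C–Br bonds and the C7–OTf bond gives 18, where the route is rejoined.

**Further compounds**
F1 | step 5 | (2R,3R)-3,5-dihydroxy-2-(7-hydroxy-2,2-dimethyl-1,3-benzodioxol-5-yl)-7-(triisopropylsilyloxy)chroman-4-one | Oc1cc([C@H]2Oc3cc(O[Si](C(C)C)(C(C)C)C(C)C)cc(O)c3C(=O)[C@@H]2O)cc4OC(C)(C)Oc14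
F2 | step 5 | (2R,3R)-2-(7-acetoxy-2,2-dimethyl-1,3-benzodioxol-5-yl)-3,5-dihydroxy-7-(triisopropylsilyloxy)chroman-4-one | CC(=O)Oc1cc([C@H]2Oc3cc(O[Si](C(C)C)(C(C)C)C(C)C)cc(O)c3C(=O)[C@@H]2O)cc4OC(C)(C)Oc14
F3 | step 5 | (2R,3R)-2-(7-acetoxy-2,2-dimethyl-1,3-benzodioxol-5-yl)-5-hydroxy-3-(mesyloxy)-7-(triisopropylsilyloxy)chroman-4-one | CC(=O)Oc1cc([C@H]2Oc3cc(O[Si](C(C)C)(C(C)C)C(C)C)cc(O)c3C(=O)[C@@H]2OS(C)(=O)=O)cc4OC(C)(C)Oc14
F4 | step 5 | (3R,4R)-4-(7-acetoxy-2,2-dimethyl-1,3-benzodioxol-5-yl)-9-hydroxy-3-(mesyloxy)-7-(triisopropylsilyloxy)-3,4-dihydro-2H-1,5-benzodioxepin-2-one | CC(=O)Oc1cc([C@H]2Oc3cc(O[Si](C(C)C)(C(C)C)C(C)C)cc(O)c3OC(=O)[C@@H]2OS(C)(=O)=O)cc4OC(C)(C)Oc14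
F5 | step 5 | methyl (2R,3S)-5-hydroxy-2-(7-hydroxy-2,2-dimethyl-1,3-benzodioxol-5-yl)-7-(triisopropylsilyloxy)-2,3-dihydro-1,4-benzodioxine-3-carboxylate | Oc1cc([C@H]2Oc3cc(O[Si](C(C)C)(C(C)C)C(C)C)cc(O)c3O[C@@H]2C(=O)OC)cc4OC(C)(C)Oc14
F6 | step 5 | methyl (2R,3S)-5-(4-allylphenoxy)-2-[7-(4-allylphenoxy)-2,2-dimethyl-1,3-benzodioxol-5-yl]-7-(triisopropylsilyloxy)-2,3-dihydro-1,4-benzodioxine-3-carboxylate | C=CCc1ccc(Oc2cc([C@H]3Oc4cc(O[Si](C(C)C)(C(C)C)C(C)C)cc(Oc5ccc(CC=C)cc5)c4O[C@@H]3C(=O)OC)cc6OC(C)(C)Oc26)cc1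
F7 | step 5 | methyl (2R,3S)-5-(4-allylphenoxy)-2-[7-(4-allylphenoxy)-2,2-dimethyl-1,3-benzodioxol-5-yl]-7-hydroxy-2,3-dihydro-1,4-benzodioxine-3-carboxylate | C=CCc1ccc(Oc2cc([C@H]3Oc4cc(O)cc(Oc5ccc(CC=C)cc5)c4O[C@@H]3C(=O)OC)cc6OC(C)(C)Oc26)cc1
F8 | step 6 | (2R,3R)-3-acetoxy-2-(7-acetoxy-2,2-dimethyl-1,3-benzodioxol-5-yl)-5-hydroxy-4-oxochroman-7-yl triflate | CC(=O)Oc1cc([C@H]2Oc3cc(OS(=O)(=O)C(F)(F)F)cc(O)c3C(=O)[C@@H]2OC(C)=O)cc4OC(C)(C)Oc14
F9 | step 6 | (3R,4R)-3-acetoxy-4-(7-acetoxy-2,2-dimethyl-1,3-benzodioxol-5-yl)-9-hydroxy-2-oxo-3,4-dihydro-2H-1,5-benzodioxepin-7-yl triflate | CC(=O)Oc1cc([C@H]2Oc3cc(OS(=O)(=O)C(F)(F)F)cc(O)c3OC(=O)[C@@H]2OC(C)=O)cc4OC(C)(C)Oc14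
F10 | step 6 | methyl (2R,3R)-3-[2,3-dihydroxy-5-(triflyloxy)phenoxy]-2-hydroxy-3-(7-hydroxy-2,2-dimethyl-1,3-benzodioxol-5-yl)propanoate | Oc1cc([C@@H](Oc2cc(OS(=O)(=O)C(F)(F)F)cc(O)c2O)[C@@H](O)C(=O)OC)cc3OC(C)(C)Oc13
F11 | step 8 | methyl (2R,3S)-5-(4-bromophenoxy)-2-[7-(4-bromophenoxy)-2,2-dimethyl-1,3-benzodioxol-5-yl]-7-(triflyloxy)-2,3-dihydro-1,4-benzodioxine-3-carboxylate | Brc1ccc(Oc2cc([C@H]3Oc4cc(OS(=O)(=O)C(F)(F)F)cc(Oc5ccc(Br)cc5)c4O[C@@H]3C(=O)OC)cc6OC(C)(C)Oc26)cc1
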